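## Retrosynthetic overview

- δ-Tocopherol ⇐ 2H-chromene (saturate C3=C4, remove the benzyl group on the C6 oxygen) ⇐ 2H-chromene-3-carbaldehyde (excise the formyl carbon on C3).
- Feature used: in the pyran ring the segment O1–C2–C3–C4, with quaternary C2 on the ring oxygen and C4 on the benzene ring, is read as the β-carbon and α-carbon of an enal joined to the carbonyl carbon of a salicylaldehyde. Cutting O1–C2 and C3–C4 gives (E)-phytenal and 5-(benzyloxy)-2-hydroxy-3-methylbenzaldehyde.
- Ring order: the benzene ring is bought; the pyran ring is the only ring made (step 5), together with the only new stereocentre, C2. C4' and C8' come from natural phytol.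
- Phytenal ⇐ phytol (allylic oxidation). The salicylaldehyde ⇐ 4-(benzyloxy)-2-methylphenol (ortho-formylation) ⇐ 4-hydroxy-2-methylbenzaldehyde (O-benzylation, Baeyer–Villiger), so the position of the benzyl group is fixed by the starting material and not by a selective monoalkylation of a hydroquinone.

Key step: step 5

Assumption: the sense of induction is taken from the usual steric model for prolinol silyl ether iminium ions (S catalyst, attack anti to the C(Ar)2OSiMe3 group, Re face of C3 of the E-enal, giving 2R); it is to be confirmed by correlation with natural (2R,4'R,8'R)-δ-tocopherol, the R catalyst being the remedy if the sense is opposite.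

## Route

Step 1
Reactants: 1 natural phytol, (2E,7R,11R)-3,7,11,15-tetramethylhexadec-2-en-1-ol
Product: 2 (2E,7R,11R)-3,7,11,15-tetramethylhexadec-2-enal (phytenal)
Conditions: activated MnO2 (excess), hexane, rt, dark
Reagents that add atoms: none
Why: MnO2 oxidation of a primary allylic alcohol is chemoselective and stops at the enal under neutral heterogeneous conditions, which should preserve the 2E geometry and does not touch C7 or C11.

Step 2
Reactants: 3 4-hydroxy-2-methylbenzaldehyde
Product: 4 4-(benzyloxy)-2-methylbenzaldehyde
Conditions: BnBr, K2CO3, DMF, rt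
Reagents that add atoms: benzyl bromide, BrCc1ccccc1
Why: Williamson ether synthesis on the only phenol places the benzyl group unambiguously on the oxygen that becomes the C6 oxygen of the chroman.

Step 3
Reactants: 4 4-(benzyloxy)-2-methylbenzaldehyde
Product: 6 4-(benzyloxy)-2-methylphenol, via aryl formate 5 (not isolated)
Conditions: mCPBA, CH2Cl2, 0 °C to rt; then K2CO3 (cat.), MeOH, rt
Reagents that add atoms: mCPBA (3-chloroperoxybenzoic acid), OOC(=O)c1cccc(Cl)c1
Why: Baeyer–Villiger (Dakin-type) oxidation, in which the electron-rich para-alkoxyaryl group migrates in preference to hydrogen, gives formate 5, and base-catalysed methanolysis then frees the phenol without touching the benzyl ether.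

Step 4
Reactants: 6 4-(benzyloxy)-2-methylphenol
Product: 7 5-(benzyloxy)-2-hydroxy-3-methylbenzaldehyde
Conditions: MgCl2, Et3N, (CH2O)n, MeCN, reflux; aq. HCl work-up
Reagents that add atoms: paraformaldehyde (formaldehyde), C=O
Why: Magnesium-mediated ortho-formylation of a phenol (Casnati–Skattebøl reaction): the magnesium phenoxide delivers formaldehyde to the only free ortho carbon through a chelate, and a second formaldehyde oxidises the resulting benzylic alkoxide by hydride transfer.

Step 5
Reactants: 2 (E)-phytenal; 7 5-(benzyloxy)-2-hydroxy-3-methylbenzaldehyde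
Product: 9 (2R)-6-(benzyloxy)-2,8-dimethyl-2-[(4R,8R)-4,8,12-trimethyltridecyl]-2H-chromene-3-carbaldehyde, via aldol adduct 8 (not isolated)
Conditions: (S)-α,α-bis[3,5-bis(trifluoromethyl)phenyl]prolinol trimethylsilyl ether (20 mol%), PhCO2H (20 mol%), toluene (concentrated), 0 °C to rt, dark
Reagents that add atoms: none
Why: The S amine and PhCO2H convert 2 into its E-iminium ion, the phenol oxygen of 7 adds reversibly to the β-carbon (C3 of 2) to form O1–C2, and the resulting enamine attacks the ortho formyl carbon to form C3–C4; dehydration of aldol 8 to the conjugated enal and hydrolysis should release 9 and the amine. The closest known reaction is the prolinol-silyl-ether-catalysed domino oxa-Michael/aldol condensation of salicylaldehydes with enals to 2H-chromene-3-carbaldehydes, established with induction for β-monosubstituted enals and without induction for β,β-disubstituted enals such as 3-methylbut-2-enal, so a tetrasubstituted C–O centre set with induction is its demanding limit. The pyran ring closes in the aldol event as a 6-(enolexo)-exo-trig cyclisation of the enamine α-carbon onto C=O; should C–C bond formation through the dienamine α-carbon come first, a 6-endo-trig oxa-Michael closure of the same iminium ion converges on 9. C2 is set by the catalyst: its C(Ar)2OSiMe3 group covers the Si face of the β-carbon of the s-trans E,E-iminium ion, so oxygen should enter on the Re face, which with methyl cis and the C16 chain trans to the iminium carbon corresponds to 2R, the remote C4' and C8' centres giving no useful bias. The step needs the 2E geometry to persist (γ-deprotonation to the dienamine scrambles it and the Z-iminium ion leads to 2S) and needs C–C bond formation at the α-carbon and not through the C3 methyl group. The geometrically pure enal from natural phytol, the acid co-catalyst, high concentration and low temperature serve the first need; the ortho placement of the single free OH and the CHO in 7 lets the enamine reach the carbonyl only through its α-carbon in a six-membered transition state, and the irreversible dehydration pulls the reversible adducts forward.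

Step 6
Reactants: 9 (2R)-6-(benzyloxy)-2,8-dimethyl-2-[(4R,8R)-4,8,12-trimethyltridecyl]-2H-chromene-3-carbaldehyde
Product: 10 (2R)-6-(benzyloxy)-2,8-dimethyl-2-[(4R,8R)-4,8,12-trimethyltridecyl]-2H-chromene
Conditions: RhCl(PPh3)3 (1.1 equiv), degassed toluene, 100–110 °C, Ar, dark
Reagents that add atoms: none
Why: Tsuji–Wilkinson decarbonylation: oxidative addition of the formyl C–H bond to monovalent rhodium, CO de-insertion and reductive elimination of the C3–H bond remove the formyl carbon as RhCl(CO)(PPh3)2, while C3=C4 cannot migrate (C2 has no hydrogen) and the quaternary C2 centre is not involved.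

Step 7
Reactants: 10 (2R)-6-(benzyloxy)-2,8-dimethyl-2-[(4R,8R)-4,8,12-trimethyltridecyl]-2H-chromene
Product: 11 δ-tocopherol, (2R)-2,8-dimethyl-2-[(4R,8R)-4,8,12-trimethyltridecyl]chroman-6-ol
Conditions: H2 (1 atm), 10% Pd/C, EtOAc/EtOH, rt
Reagents that add atoms: none
Why: Heterogeneous catalytic hydrogenation saturates the cis-disubstituted styrenic C3=C4 bond and hydrogenolyses the benzyl aryl ether in one operation; no stereocentre is formed (C3 and C4 become CH2) and the quaternary C2 and the chain centres are untouched.

## Compound list

1 | natural phytol, (2E,7R,11R)-3,7,11,15-tetramethylhexadec-2-en-1-ol | OC/C=C(\C)CCC[C@H](C)CCC[C@H](C)CCCC(C)C | starting material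
2 | (2E,7R,11R)-3,7,11,15-tetramethylhexadec-2-enal (phytenal) | O=C/C=C(\C)CCC[C@H](C)CCC[C@H](C)CCCC(C)C | intermediate
3 | 4-hydroxy-2-methylbenzaldehyde | Cc1cc(O)ccc1C=O | starting material
4 | 4-(benzyloxy)-2-methylbenzaldehyde | Cc1cc(OCc2ccccc2)ccc1C=O | intermediate
5 | 4-(benzyloxy)-2-methylphenyl formate | Cc1cc(OCc2ccccc2)ccc1OC=O | intermediate (not isolated)
6 | 4-(benzyloxy)-2-methylphenol | Cc1cc(OCc2ccccc2)ccc1O | intermediate
7 | 5-(benzyloxy)-2-hydroxy-3-methylbenzaldehyde | Cc1cc(OCc2ccccc2)cc(C=O)c1O | intermediate
8 | (2R)-6-(benzyloxy)-4-hydroxy-2,8-dimethyl-2-[(4R,8R)-4,8,12-trimethyltridecyl]-3,4-dihydro-2H-chromene-3-carbaldehyde (aldol adduct, C3/C4 isomers) | O=CC1C(O)c2cc(OCc3ccccc3)cc(C)c2O[C@]1(C)CCC[C@H](C)CCC[C@H](C)CCCC(C)C | intermediate (not isolated)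
9 | (2R)-6-(benzyloxy)-2,8-dimethyl-2-[(4R,8R)-4,8,12-trimethyltridecyl]-2H-chromene-3-carbaldehyde | O=CC1=Cc2cc(OCc3ccccc3)cc(C)c2O[C@]1(C)CCC[C@H](C)CCC[C@H](C)CCCC(C)C | intermediate
10 | (2R)-6-(benzyloxy)-2,8-dimethyl-2-[(4R,8R)-4,8,12-trimethyltridecyl]-2H-chromene | C1=Cc2cc(OCc3ccccc3)cc(C)c2O[C@]1(C)CCC[C@H](C)CCC[C@H](C)CCCC(C)C | intermediate
11 | δ-tocopherol, (2R)-2,8-dimethyl-2-[(4R,8R)-4,8,12-trimethyltridecyl]chroman-6-ol | Cc1cc(O)cc2c1O[C@](C)(CCC[C@H](C)CCC[C@H](C)CCCC(C)C)CC2 | target

## Step count and risks

Total steps: 7. Longest linear sequence: 6 steps (3 → 4 → 6 → 7 → 9 → 10 → 11); phytenal 2 is one step from 1.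

**1. Step 5 (key annulation).**
- What may go wrong: the hindered β,β-disubstituted iminium ion may lose a γ-proton faster than its β-carbon accepts the phenol. The dienamine so formed scrambles the 2E/2Z geometry, which lowers the facial fidelity at C2. It can also attack the formyl group of 7 through the carbon of the C3 methyl group, so that material drains into a vinylogous aldol/oxa-Michael annulation instead of the intended one.
- Fallback: that second manifold is used on purpose. Setting out from 2 and 7, the enantiomeric R catalyst in toluene without acid should give the bridged lactol F1 by vinylogous aldol addition, oxa-Michael closure onto C3 of the enal and lactol formation. In F1 pyran carbon C3 comes from the methyl group, and C2/C1 of phytenal sit on chroman C2 as a CH2–CH(OH)–O bridge to C4.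
- The R catalyst is expected to give 2R here because ring carbon C3 and the C2 methyl group exchange their origins; this is to be confirmed by correlation.
- Stoichiometric RhCl(PPh3)3 in hot toluene should decarbonylate the open hydroxy-aldehyde form of F1, turning the CH2CHO arm into the C2 methyl group and giving chroman-4-ol F2.
- Mesylation and elimination (MsCl, Et3N, then DBU if needed) should give 10, where the route is rejoined before step 7.

**2. Step 6 (decarbonylation).**
- What may go wrong: CO extrusion from the hindered, conjugated formyl group may need temperatures at which the 2H-chromene ring of 9 or 10 opens reversibly to an ortho-quinone methide (retro oxa-6π electrocyclisation), which would scramble C2. The extrusion itself may also stall.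
- Fallback: the last two operations are inverted so that no 2H-chromene is heated. From 9, H2 over 10% Pd/C (EtOAc, rt) should saturate C3=C4 and cleave the benzyl ether to give hydroxy aldehyde F3 (C3 epimers, both converging).
- RhCl(PPh3)3 (1.1 equiv, PhCN or xylene, 130–140 °C) should then decarbonylate this chroman-3-carbaldehyde, whose C2 centre cannot open, directly to 11.

**3. Step 7 (hydrogenation).**
- What may go wrong: on palladium the allylic aryl ether bond O1–C2 of 10 may undergo hydrogenolysis (ring opening to a phenol) in competition with saturation of C3=C4.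
- Fallback: the alkene is reduced without a metal. From 10, diimide (potassium azodicarboxylate, AcOH, MeOH/CH2Cl2, rt) should saturate C3=C4 to δ-tocopherol benzyl ether F4, which is no longer an allylic ether.
- Hydrogenolysis of the benzyl group (H2, Pd(OH)2/C, EtOAc, rt) then gives 11.

## Further compounds

F1 | step 5 | (2R,6R)-8-(benzyloxy)-10-methyl-2-[(4R,8R)-4,8,12-trimethyltridecyl]-3,4-dihydro-2H,6H-2,6-methano-1,5-benzodioxocin-4-ol (bridged lactol, C4 epimers) | Cc1cc(OCc3ccccc3)cc2c1O[C@](CC(O)O4)(CCC[C@H](C)CCC[C@H](C)CCCC(C)C)C[C@H]24
F2 | step 5 | (2R,4R)-6-(benzyloxy)-2,8-dimethyl-2-[(4R,8R)-4,8,12-trimethyltridecyl]-3,4-dihydro-2H-chromen-4-ol | Cc1cc(OCc3ccccc3)cc2c1O[C@](C)(CCC[C@H](C)CCC[C@H](C)CCCC(C)C)C[C@H]2O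
F3 | step 6 | (2R)-6-hydroxy-2,8-dimethyl-2-[(4R,8R)-4,8,12-trimethyltridecyl]-3,4-dihydro-2H-chromene-3-carbaldehyde (C3 epimers) | O=CC1Cc2cc(O)cc(C)c2O[C@]1(C)CCC[C@H](C)CCC[C@H](C)CCCC(C)C
F4 | step 7 | (2R)-6-(benzyloxy)-2,8-dimethyl-2-[(4R,8R)-4,8,12-trimethyltridecyl]-3,4-dihydro-2H-chromene (δ-tocopherol benzyl ether) | Cc1cc(OCc3ccccc3)cc2c1O[C@](C)(CCC[C@H](C)CCC[C@H](C)CCCC(C)C)CC2
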